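**Plan**

- In the dihydropyran of the target (O1, C2 aryl, C3 acetoxymethyl, C4, C5 benzofuran-2-yl, C6), C6 is a single CH at the aldehyde oxidation level held between O1 and the heterobenzylic C5. That is the pattern left by carbon monoxide inserted between a carbinol oxygen and a conjugated alkene.
- Retrosynthesis: hydrate C5=C6 to a lactol; cut O1–C6 and C5–C6 (hydroformylation with lactol closure); cut C4=C5 (cross-metathesis); cut C2–C3 (carbonyl allylation); in the benzofuran cut the aryl–C3' and O–C2' bonds (Sonogashira coupling and cyclisation).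
- Forward: the chain C2–C3–C4 is made first, the separately built benzofuran is attached as its 2-vinyl derivative, and the pyran ring is closed by CO. Dehydration and desilylation finish the route.
- Stereochemistry: C2 (R) and C3 (S) both arise in one iridium-catalysed anti-selective, enantioselective (hydroxymethyl)allylation of silylated vanillin and are not touched afterwards. The C5 and C6 centres formed on ring closure disappear on dehydration.

Key step: step 11

Assumption: the (R)-SEGPHOS iridium catalyst is taken to attack the aldehyde face that leads to the (1R,2S)-diol, by analogy with related transfer-hydrogenative allylations of aryl aldehydes; if the opposite sense is found, (S)-SEGPHOS is used with no other change.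

Abbreviations: TIPS = triisopropylsilyl, TBS = tert-butyldimethylsilyl, Ms = methanesulfonyl. Pyran atoms are numbered O1, C2–C6 as in the target throughout.

**Route**

Step 1
Reactants: 1 vanillin
Product: 2 3-methoxy-4-(TIPS-oxy)benzaldehyde
Conditions: TIPSCl, imidazole, DMF, rt
Reagents that add atoms: triisopropylsilyl chloride, CC(C)[Si](Cl)(C(C)C)C(C)C
Why: Imidazole-promoted O-silylation of a phenol; the bulky TIPS ether next to the methoxy group is chosen because it should survive carbonate base and isopropanol at 90 °C in step 3 and still leave with fluoride at the end.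

Step 2
Reactants: 3 (Z)-but-2-ene-1,4-diol
Product: 4 4,7-dihydro-1,3-dioxepin-2-one
Conditions: ClCO2Et (2 equiv), Et3N (2 equiv), THF, 0 °C
Reagents that add atoms: ethyl chloroformate, CCOC(=O)Cl
Why: Cyclic carbonate formation by O-acylation and base-mediated intramolecular transcarbonation, the cis alkene holding the two oxygens close enough for closure of the seven-membered ring.

Step 3
Reactants: 2 3-methoxy-4-(TIPS-oxy)benzaldehyde; 4 4,7-dihydro-1,3-dioxepin-2-one
Product: 5 (1R,2S)-2-ethenyl-1-[3-methoxy-4-(TIPS-oxy)phenyl]propane-1,3-diol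
Conditions: [Ir(cod)Cl]2 (2.5 mol %), (R)-SEGPHOS (5 mol %), 4-cyano-3-nitrobenzoic acid (10 mol %), Cs2CO3 (20 mol %), i-PrOH (2 equiv), THF, 90 °C
Reagents that add atoms: none
Why: Krische-type iridium-catalysed transfer-hydrogenative carbonyl (hydroxymethyl)allylation, in which ionisation of the allylic carbonate and loss of CO2 give an (E)-σ-(hydroxymethyl)allyliridium species that adds to the aldehyde through a closed chair transition state (anti relationship of the future C2 and C3), while the cyclometallated iridium–SEGPHOS complex selects the aldehyde face and so the absolute configuration.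

Step 4
Reactants: 5 (1R,2S)-2-ethenyl-1-[3-methoxy-4-(TIPS-oxy)phenyl]propane-1,3-diol
Product: 6 (2S,3R)-2-ethenyl-3-hydroxy-3-[3-methoxy-4-(TIPS-oxy)phenyl]propyl acetate
Conditions: AcCl (1.05 equiv), 2,4,6-collidine, CH2Cl2, −78 °C
Reagents that add atoms: acetyl chloride, CC(=O)Cl
Why: Sterically controlled selective O-acetylation of the primary hydroxyl of a 1,3-diol, the secondary benzylic hydroxyl between the aryl ring and the branched carbon reacting much more slowly with a weak hindered base at low temperature.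

Step 5
Reactants: 7 2-bromo-1,4-dimethoxybenzene
Product: 8 1-(4-bromo-2,5-dimethoxyphenyl)ethanone
Conditions: AcCl, AlCl3, CH2Cl2, 0 °C
Reagents that add atoms: acetyl chloride, CC(=O)Cl
Why: Friedel–Crafts acylation at the position ortho to a methoxy group and para to bromine, the most activated and least hindered site, which places the acetyl group para to the halogen.

Step 6
Reactants: 8 1-(4-bromo-2,5-dimethoxyphenyl)ethanone
Product: 9 1-(4-bromo-2,5-dihydroxyphenyl)ethanone
Conditions: BBr3 (3 equiv), CH2Cl2, −78 °C to rt; H2O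
Reagents that add atoms: none
Why: Boron tribromide demethylation of both aryl methyl ethers (bromide attack on the boron-complexed ether), to which the aryl bromide and the aryl ketone are inert.

Step 7
Reactants: 9 1-(4-bromo-2,5-dihydroxyphenyl)ethanone; 10 but-3-yn-2-ol (racemic)
Product: 12 1-[5-hydroxy-2-(1-hydroxyethyl)-1-benzofuran-6-yl]ethanone (racemic), via alkynylhydroquinone 11 (not isolated)
Conditions: PdCl2(PPh3)2 (3 mol %), CuI (6 mol %), Et3N, DMF, 70 °C, degassed
Reagents that add atoms: none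
Why: Domino Sonogashira coupling and cycloisomerisation, the bromide being activated by the para acetyl group and the only hydroxyl ortho to the new alkyne closing the furan by 5-endo-dig hydroalkoxylation.

Step 8
Reactants: 12 1-[5-hydroxy-2-(1-hydroxyethyl)-1-benzofuran-6-yl]ethanone
Product: 13 1-[5-(TBS-oxy)-2-(1-hydroxyethyl)-1-benzofuran-6-yl]ethanone (racemic)
Conditions: NaH (1.0 equiv), THF, 0 °C; TBSCl (1.05 equiv), 0 °C to rt
Reagents that add atoms: tert-butyldimethylsilyl chloride, CC(C)(C)[Si](C)(C)Cl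
Why: Chemoselective O-silylation through the sodium phenoxide, since one equivalent of hydride removes only the phenolic proton and the neutral secondary alcohol does not react with the silyl chloride in the absence of an amine catalyst.

Step 9
Reactants: 13 1-[5-(TBS-oxy)-2-(1-hydroxyethyl)-1-benzofuran-6-yl]ethanone
Product: 15 1-[5-(TBS-oxy)-2-ethenyl-1-benzofuran-6-yl]ethanone, via secondary mesylate 14 (not isolated)
Conditions: MsCl, Et3N, CH2Cl2, 0 °C; then DBU, rt; BHT added, product used at once
Reagents that add atoms: none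
Why: Sulfonylation of the heterobenzylic alcohol followed by base-induced β-elimination gives the conjugated vinyl group, and the aryl silyl ether and the ketone are inert to amine bases in dichloromethane.

Step 10
Reactants: 6 (2S,3R)-2-ethenyl-3-hydroxy-3-[3-methoxy-4-(TIPS-oxy)phenyl]propyl acetate; 15 1-[5-(TBS-oxy)-2-ethenyl-1-benzofuran-6-yl]ethanone
Product: 16 (2S,3E)-4-[6-acetyl-5-(TBS-oxy)-1-benzofuran-2-yl]-2-{(R)-hydroxy[3-methoxy-4-(TIPS-oxy)phenyl]methyl}but-3-en-1-yl acetate
Conditions: second-generation Hoveyda–Grubbs catalyst RuCl2(SIMes)(=CH-C6H4-2-OiPr) (5 mol %), 15 (2.5 equiv), CH2Cl2, 40 °C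
Reagents that add atoms: none
Why: Olefin cross-metathesis between a fast-reacting vinylarene and an allylically branched terminal alkene that does not homodimerise, giving the conjugated 1,2-disubstituted alkene as its thermodynamically preferred E isomer without involving the allylic stereocentre.

Step 11
Reactants: 16 (2S,3E)-4-[6-acetyl-5-(TBS-oxy)-1-benzofuran-2-yl]-2-{(R)-hydroxy[3-methoxy-4-(TIPS-oxy)phenyl]methyl}but-3-en-1-yl acetate
Product: 18 [(2R,3S)-5-[6-acetyl-5-(TBS-oxy)-1-benzofuran-2-yl]-6-hydroxy-2-[3-methoxy-4-(TIPS-oxy)phenyl]oxan-3-yl]methyl acetate (C5/C6 epimer mixture), via hydroxy aldehyde 17 (not isolated)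
Conditions: Rh(acac)(CO)2 (2 mol %), P(O-2,4-tBu2C6H3)3 (8 mol %), CO/H2 (1:1, 40 bar), toluene, 60 °C
Reagents that add atoms: carbon monoxide, [C-]#[O+]
Why: The phosphite-modified rhodium hydride adds across C4=C5 with rhodium on C5, where the alkyl is stabilised as an η3 heterobenzylic species by the benzofuran and lies away from the branched C3; CO insertion and hydrogenolysis then give the α-benzofuranyl aldehyde 17, which is the branched-selective hydroformylation known for β-substituted vinylarenes. The C2 hydroxyl adds to this aldehyde in a 6-exo-trig closure to give the six-membered lactol, as in tandem hydroformylation–cyclisation of unsaturated alcohols. The new centres are not controlled: C5 is an epimerisable α-aryl aldehyde carbon and C6 is an anomeric carbon under ring–chain equilibrium, and both become sp2 in step 12. The step needs formylation at C5 and not C4 (which would give a five-membered lactol) and formylation in preference to hydrogenation. The benzofuran conjugation, the steric shielding of C4 by C3, the moderate temperature and the high CO pressure should secure this. The same CO pressure disfavours β-hydride elimination towards C3, so C2 and C3 stay as set in step 3.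

Step 12
Reactants: 18 lactol, [(2R,3S)-5-[6-acetyl-5-(TBS-oxy)-1-benzofuran-2-yl]-6-hydroxy-2-[3-methoxy-4-(TIPS-oxy)phenyl]oxan-3-yl]methyl acetate
Product: 20 [(2R,3S)-5-[6-acetyl-5-(TBS-oxy)-1-benzofuran-2-yl]-2-[3-methoxy-4-(TIPS-oxy)phenyl]-3,4-dihydro-2H-pyran-3-yl]methyl acetate, via anomeric mesylate 19 (not isolated)
Conditions: MsCl (1.5 equiv), Et3N (4 equiv), CH2Cl2, 0 °C to rt
Reagents that add atoms: none
Why: Glycal-type dehydration of a lactol through its anomeric sulfonate, in which ionisation assisted by O1 and loss of the acidic heterobenzylic C5 proton give the enol ether conjugated with the benzofuran, removing the C5 and C6 centres without involving C2 or C3.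

Step 13
Reactants: 20 [(2R,3S)-5-[6-acetyl-5-(TBS-oxy)-1-benzofuran-2-yl]-2-[3-methoxy-4-(TIPS-oxy)phenyl]-3,4-dihydro-2H-pyran-3-yl]methyl acetate
Product: 21 propolis-benzofuran A, [(2R,3S)-5-(6-acetyl-5-hydroxy-1-benzofuran-2-yl)-2-(4-hydroxy-3-methoxyphenyl)-3,4-dihydro-2H-pyran-3-yl]methyl acetate
Conditions: Bu4NF (2.5 equiv), AcOH (2.5 equiv), THF, 0 °C
Reagents that add atoms: none
Why: Fluoride-mediated cleavage of both aryl silyl ethers, with acetic acid buffering so that the primary acetate, the enol ether and the para-hydroxybenzylic C2–O1 bond are not exposed to phenoxide or free base.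

**Compound list**

1 | vanillin | COc1cc(C=O)ccc1O | starting material
2 | 3-methoxy-4-(TIPS-oxy)benzaldehyde | COc1cc(C=O)ccc1O[Si](C(C)C)(C(C)C)C(C)C | intermediate
3 | (Z)-but-2-ene-1,4-diol | OC/C=C\CO | starting material
4 | 4,7-dihydro-1,3-dioxepin-2-one | O=C1OCC=CCO1 | intermediate
5 | (1R,2S)-2-ethenyl-1-[3-methoxy-4-(TIPS-oxy)phenyl]propane-1,3-diol | COc1cc([C@H](O)[C@H](CO)C=C)ccc1O[Si](C(C)C)(C(C)C)C(C)C | intermediate
6 | (2S,3R)-2-ethenyl-3-hydroxy-3-[3-methoxy-4-(TIPS-oxy)phenyl]propyl acetate | COc1cc([C@H](O)[C@H](COC(C)=O)C=C)ccc1O[Si](C(C)C)(C(C)C)C(C)C | intermediate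
7 | 2-bromo-1,4-dimethoxybenzene | COc1ccc(OC)c(Br)c1 | starting material
8 | 1-(4-bromo-2,5-dimethoxyphenyl)ethanone | CC(=O)c1cc(OC)c(Br)cc1OC | intermediate
9 | 1-(4-bromo-2,5-dihydroxyphenyl)ethanone | CC(=O)c1cc(O)c(Br)cc1O | intermediate
10 | but-3-yn-2-ol (racemic) | CC(O)C#C | starting material
11 | 1-[2,5-dihydroxy-4-(3-hydroxybut-1-yn-1-yl)phenyl]ethanone (racemic, not isolated) | CC(=O)c1cc(O)c(C#CC(C)O)cc1O | intermediate
12 | 1-[5-hydroxy-2-(1-hydroxyethyl)-1-benzofuran-6-yl]ethanone (racemic) | CC(O)c1cc2cc(O)c(C(C)=O)cc2o1 | intermediate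
13 | 1-[5-(TBS-oxy)-2-(1-hydroxyethyl)-1-benzofuran-6-yl]ethanone (racemic) | CC(O)c1cc2cc(O[Si](C)(C)C(C)(C)C)c(C(C)=O)cc2o1 | intermediate
14 | 1-[6-acetyl-5-(TBS-oxy)-1-benzofuran-2-yl]ethyl methanesulfonate (racemic, not isolated) | CC(OS(C)(=O)=O)c1cc2cc(O[Si](C)(C)C(C)(C)C)c(C(C)=O)cc2o1 | intermediate
15 | 1-[5-(TBS-oxy)-2-ethenyl-1-benzofuran-6-yl]ethanone | C=Cc1cc2cc(O[Si](C)(C)C(C)(C)C)c(C(C)=O)cc2o1 | intermediate
16 | (2S,3E)-4-[6-acetyl-5-(TBS-oxy)-1-benzofuran-2-yl]-2-{(R)-hydroxy[3-methoxy-4-(TIPS-oxy)phenyl]methyl}but-3-en-1-yl acetate | COc1cc([C@H](O)[C@H](COC(C)=O)/C=C/c2cc3cc(O[Si](C)(C)C(C)(C)C)c(C(C)=O)cc3o2)ccc1O[Si](C(C)C)(C(C)C)C(C)C | intermediate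
17 | (2S)-4-[6-acetyl-5-(TBS-oxy)-1-benzofuran-2-yl]-2-{(R)-hydroxy[3-methoxy-4-(TIPS-oxy)phenyl]methyl}-5-oxopentyl acetate (C4 epimers, not isolated) | COc1cc([C@H](O)[C@H](COC(C)=O)CC(C=O)c2cc3cc(O[Si](C)(C)C(C)(C)C)c(C(C)=O)cc3o2)ccc1O[Si](C(C)C)(C(C)C)C(C)C | intermediate
18 | [(2R,3S)-5-[6-acetyl-5-(TBS-oxy)-1-benzofuran-2-yl]-6-hydroxy-2-[3-methoxy-4-(TIPS-oxy)phenyl]oxan-3-yl]methyl acetate (mixed at C5 and C6) | COc1cc([C@@H]2OC(O)C(c3cc4cc(O[Si](C)(C)C(C)(C)C)c(C(C)=O)cc4o3)C[C@H]2COC(C)=O)ccc1O[Si](C(C)C)(C(C)C)C(C)C | intermediate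
19 | [(2R,3S)-5-[6-acetyl-5-(TBS-oxy)-1-benzofuran-2-yl]-6-(methanesulfonyloxy)-2-[3-methoxy-4-(TIPS-oxy)phenyl]oxan-3-yl]methyl acetate (mixed at C5 and C6, not isolated) | COc1cc([C@@H]2OC(OS(C)(=O)=O)C(c3cc4cc(O[Si](C)(C)C(C)(C)C)c(C(C)=O)cc4o3)C[C@H]2COC(C)=O)ccc1O[Si](C(C)C)(C(C)C)C(C)C | intermediate
20 | [(2R,3S)-5-[6-acetyl-5-(TBS-oxy)-1-benzofuran-2-yl]-2-[3-methoxy-4-(TIPS-oxy)phenyl]-3,4-dihydro-2H-pyran-3-yl]methyl acetate | COc1cc([C@@H]2OC=C(c3cc4cc(O[Si](C)(C)C(C)(C)C)c(C(C)=O)cc4o3)C[C@H]2COC(C)=O)ccc1O[Si](C(C)C)(C(C)C)C(C)C | intermediate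
21 | propolis-benzofuran A, [(2R,3S)-5-(6-acetyl-5-hydroxy-1-benzofuran-2-yl)-2-(4-hydroxy-3-methoxyphenyl)-3,4-dihydro-2H-pyran-3-yl]methyl acetate | COc1cc([C@@H]2OC=C(c3cc4cc(O)c(C(C)=O)cc4o3)C[C@H]2COC(C)=O)ccc1O | target

**Count**

Total steps: 13. Longest linear sequence: 9 steps (steps 5, 6, 7, 8, 9, 10, 11, 12, 13, from 7 to 21).

**Steps most likely to fail**

Step 11. Rhodium may be delivered to C4 instead of C5, the conjugated alkene may be hydrogenated, the hindered internal alkene may turn over slowly, or the double bond may migrate towards C3 with loss of that centre. The fallback keeps CO as the source of C6 but uses the reliable linear mode on the terminal alkene and attaches the benzofuran afterwards; it sets out from 6 and rejoins the route at 21. Linear-selective hydroformylation of 6 (Rh(acac)(CO)2, Xantphos, CO/H2) with in situ lactolisation should give the C5-unsubstituted lactol F1. MsCl and Et3N should dehydrate it to the dihydropyran F2. NIS with catalytic AgNO3 should iodinate the enol ether at C5 to give the 5-iodo-dihydropyran F3. Sonogashira coupling with ethynyltrimethylsilane should give the silylated enyne F4, and AgNO3-catalysed protodesilylation in aqueous acetone the terminal enyne F5. Sonogashira coupling of F5 with 9 and cyclisation in the same flask, as in step 7, should build the benzofuran on C5 and give the mono-silylated enol ether F6. Buffered Bu4NF as in step 13 should then give 21.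

Step 10. The vinylbenzofuran 15 may polymerise or dimerise faster than it crosses, and the ruthenium catalyst may die before the hindered alkene is consumed. The fallback avoids 15 by building the benzofuran onto an enyne; it sets out from 6 and rejoins at 16. Cross-metathesis of 6 with vinylboronic acid pinacol ester should give the (E)-alkenylboronate F7. Suzuki–Miyaura coupling with (bromoethynyl)trimethylsilane (Pd(PPh3)4, K3PO4) should give the silylated dienyne precursor F8, and AgNO3-catalysed protodesilylation the terminal enyne F9. Sonogashira coupling with 9 and in situ cyclisation should give the phenol F10, which is 16 without its TBS group. Phenoxide silylation as in step 8 should convert F10 into 16.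

Step 3. Facial or anti/syn selectivity may be insufficient with this electron-rich aldehyde, and the aryl silyl ether may be partly cleaved by carbonate at 90 °C. The fallback replaces the iridium coupling by an acid-catalysed allylboration at low temperature; it sets out from 2 and rejoins at 6, skipping steps 2 and 4. The (E)-allylboronate F11, made by cross-metathesis of allylboronic acid pinacol ester with commercial (Z)-but-2-ene-1,4-diyl diacetate, should add to 2 under a chiral phosphoric acid ((R)-TRIP, toluene, −30 °C) through a chair transition state, giving the anti acetate 6 directly.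

**Further compounds**

F1 | step 11 | [(2R,3S)-6-hydroxy-2-[3-methoxy-4-(TIPS-oxy)phenyl]oxan-3-yl]methyl acetate (anomer mixture) | COc1cc([C@@H]2OC(O)CC[C@H]2COC(C)=O)ccc1O[Si](C(C)C)(C(C)C)C(C)C
F2 | step 11 | [(2R,3S)-2-[3-methoxy-4-(TIPS-oxy)phenyl]-3,4-dihydro-2H-pyran-3-yl]methyl acetate | COc1cc([C@@H]2OC=CC[C@H]2COC(C)=O)ccc1O[Si](C(C)C)(C(C)C)C(C)C
F3 | step 11 | [(2R,3S)-5-iodo-2-[3-methoxy-4-(TIPS-oxy)phenyl]-3,4-dihydro-2H-pyran-3-yl]methyl acetate | COc1cc([C@@H]2OC=C(I)C[C@H]2COC(C)=O)ccc1O[Si](C(C)C)(C(C)C)C(C)C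
F4 | step 11 | [(2R,3S)-2-[3-methoxy-4-(TIPS-oxy)phenyl]-5-[(trimethylsilyl)ethynyl]-3,4-dihydro-2H-pyran-3-yl]methyl acetate | COc1cc([C@@H]2OC=C(C#C[Si](C)(C)C)C[C@H]2COC(C)=O)ccc1O[Si](C(C)C)(C(C)C)C(C)C
F5 | step 11 | [(2R,3S)-5-ethynyl-2-[3-methoxy-4-(TIPS-oxy)phenyl]-3,4-dihydro-2H-pyran-3-yl]methyl acetate | COc1cc([C@@H]2OC=C(C#C)C[C@H]2COC(C)=O)ccc1O[Si](C(C)C)(C(C)C)C(C)C
F6 | step 11 | [(2R,3S)-5-(6-acetyl-5-hydroxy-1-benzofuran-2-yl)-2-[3-methoxy-4-(TIPS-oxy)phenyl]-3,4-dihydro-2H-pyran-3-yl]methyl acetate | COc1cc([C@@H]2OC=C(c3cc4cc(O)c(C(C)=O)cc4o3)C[C@H]2COC(C)=O)ccc1O[Si](C(C)C)(C(C)C)C(C)C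
F7 | step 10 | (2S,3E)-2-{(R)-hydroxy[3-methoxy-4-(TIPS-oxy)phenyl]methyl}-4-(4,4,5,5-tetramethyl-1,3,2-dioxaborolan-2-yl)but-3-en-1-yl acetate | COc1cc([C@H](O)[C@H](COC(C)=O)/C=C/B2OC(C)(C)C(C)(C)O2)ccc1O[Si](C(C)C)(C(C)C)C(C)C
F8 | step 10 | (2S,3E)-2-{(R)-hydroxy[3-methoxy-4-(TIPS-oxy)phenyl]methyl}-6-(trimethylsilyl)hex-3-en-5-yn-1-yl acetate | COc1cc([C@H](O)[C@H](COC(C)=O)/C=C/C#C[Si](C)(C)C)ccc1O[Si](C(C)C)(C(C)C)C(C)C
F9 | step 10 | (2S,3E)-2-{(R)-hydroxy[3-methoxy-4-(TIPS-oxy)phenyl]methyl}hex-3-en-5-yn-1-yl acetate | COc1cc([C@H](O)[C@H](COC(C)=O)/C=C/C#C)ccc1O[Si](C(C)C)(C(C)C)C(C)C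
F10 | step 10 | (2S,3E)-4-(6-acetyl-5-hydroxy-1-benzofuran-2-yl)-2-{(R)-hydroxy[3-methoxy-4-(TIPS-oxy)phenyl]methyl}but-3-en-1-yl acetate | COc1cc([C@H](O)[C@H](COC(C)=O)/C=C/c2cc3cc(O)c(C(C)=O)cc3o2)ccc1O[Si](C(C)C)(C(C)C)C(C)C
F11 | step 3 | (E)-4-(4,4,5,5-tetramethyl-1,3,2-dioxaborolan-2-yl)but-2-en-1-yl acetate | CC(=O)OC/C=C/CB1OC(C)(C)C(C)(C)O1
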